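**Retrosynthetic overview**
1. The target is cut at C8–C9. Hydrolysis of a C14 peroxyketal, diimide saturation of C8=C9 and C11=C12, and a Wittig union lead back to a C1–C8 dioxane aldehyde and a C9–C18 phosphonium salt.
2. The C9–C18 salt comes from a C11=C12 Wittig reaction between a ylide made from (S)-3-bromo-2-methylpropanol (C9–C11, carries C10) and a C12 aldehyde. Its C14 peroxy centre is made by opening the linalool oxetane with H2O2 (inversion).
3. In the core, the C1 ester comes from cleavage of an alkene. The C2–C3 bond and both stereocentres come from addition of a chiral (E)-crotylsilane to the C3 peroxycarbenium ion of a 3-methoxy-1,2-dioxane.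
4. The 1,2-dioxane (O1–O2–C3–C4–C5–C6) is the only ring and is formed first, by 6-exo attack of a C3 hydroperoxyacetal on C6 of an oxetane (O–C6–C7–C8). The feature behind this is that C6 is a fully substituted peroxy carbon whose two carbon arms (ring C5H2, chain C7H2) are nearly alike, while C3–C8 with the C6 methyl is the linalool skeleton with the carbinol carbon as C6. C6, and likewise C14, is therefore set by stereospecific inversion and not by face selection.
5. The oxetane is made from (R)-linalool by hydroboration and ring closure, and it supplies both C6 and C14.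

Key step: step 6

Assumption: locants C1–C18 are those of the target chain (C1 ester carbon, O1 on C6, O2 on C3, chain C7–C18) and are kept for all intermediates; (R)-linalool and (S)-but-3-yn-2-ol of high enantiomeric purity are taken as commercial; CIP descriptors of C6, C10 and C14 change along the route with substituent priorities while the spatial arrangement stays that of the target.

**Route**

Step 1
Reactants: 1 (R)-(−)-linalool
Product: 2 (3R)-3,7-dimethyloct-6-ene-1,3-diol
Conditions: 9-BBN (9-borabicyclo[3.3.1]nonane, 2.2 equiv), THF, 0 °C → rt; then NaOH, H2O2, H2O, 0 °C → rt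
Reagents that add atoms: hydrogen peroxide, OO
Why: Hydroboration–oxidation with the bulky borane should take the monosubstituted C7=C8 alkene in the anti-Markovnikov sense and leave the trisubstituted alkene, and the carbinol centre is not touched.

Step 2
Reactants: 2 (3R)-3,7-dimethyloct-6-ene-1,3-diol
Product: 4 (2R)-2-methyl-2-(4-methylpent-3-en-1-yl)oxetane, via monotosylate 3 (not isolated)
Conditions: n-BuLi (1.0 equiv), THF, 0 °C; TsCl (1.0 equiv); then KOtBu (1.2 equiv), 0 → 40 °C
Reagents that add atoms: none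
Why: The primary alkoxide is sulfonylated first, and the tertiary alkoxide then displaces the tosylate at the primary carbon (4-exo-tet intramolecular Williamson etherification), so the C–O bond at the stereocentre is never broken and its configuration is retained.

Step 3
Reactants: 4 (2R)-2-methyl-2-(4-methylpent-3-en-1-yl)oxetane
Product: 6 3-[(2R)-2-methyloxetan-2-yl]propanal, via ozonide 5 (not isolated)
Conditions: O3, CH2Cl2, −78 °C; then PPh3 (1.1 equiv), −78 °C → rt
Reagents that add atoms: ozone, [O-][O+]=O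
Why: Ozonolysis with reductive work-up (Criegee mechanism) cleaves the only alkene to the C3 aldehyde, and neither ozone nor PPh3 attacks the oxetane.

Step 4
Reactants: 6 3-[(2R)-2-methyloxetan-2-yl]propanal; 7 (methoxymethyl)triphenylphosphonium chloride
Product: 9 (2R)-2-(4-methoxybut-3-en-1-yl)-2-methyloxetane (E/Z mixture), via methoxymethylene ylide 8 (not isolated)
Conditions: 7 (1.4 equiv), KOtBu (1.3 equiv), THF, 0 °C; then 6, 0 °C → rt
Reagents that add atoms: none
Why: Wittig methoxymethylenation with the preformed non-stabilised ylide adds the one carbon that will leave again as methyl formate, and the E/Z mixture is of no consequence because the alkene is cleaved in step 5.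

Step 5
Reactants: 9 (2R)-2-(4-methoxybut-3-en-1-yl)-2-methyloxetane
Product: 11 1-methoxy-3-[(2R)-2-methyloxetan-2-yl]propyl hydroperoxide (both epimers at the acetal carbon C3), via carbonyl oxide 10 (not isolated)
Conditions: O3, CH2Cl2/MeOH (3:1), NaHCO3, −78 °C; N2 purge; concentration below rt, no reductant
Reagents that add atoms: ozone, [O-][O+]=O; methanol, CO
Why: In the ozonolysis of an enol ether the primary ozonide fragments (Criegee mechanism) so that the oxygenated carbon leaves as methyl formate and the carbonyl oxide sits on C3, where methanol adds to give the α-methoxy hydroperoxide, and no reductant is used so that the O–O bond is kept.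

Step 6
Reactants: 11 1-methoxy-3-[(2R)-2-methyloxetan-2-yl]propyl hydroperoxide
Product: 12 (6S)-6-(2-hydroxyethyl)-3-methoxy-6-methyl-1,2-dioxane (C3 epimers)
Conditions: Me3SiOTf (0.2 equiv), CH2Cl2, −78 → −30 °C; Et3N, aq. NaHCO3
Reagents that add atoms: none
Why: The silyl triflate coordinates the oxetane oxygen, and the terminal oxygen of the C3 hydroperoxyacetal attacks the tertiary carbon C6 from the side opposite the breaking C6–O bond, an SN2-like substitution with a loose transition state that releases the strain of the four-membered ring. The closest known reaction type is the Lewis acid-promoted opening of 2,2-disubstituted oxetanes by hydrogen peroxide, alkyl hydroperoxides and tethered hydroperoxides or hydroperoxyacetals, which takes place at the more substituted carbon with inversion. The 1,2-dioxane ring (O1–O2–C3–C4–C5–C6) closes in the 6-exo-tet mode, the breaking C6–O bond lying outside the new ring. C6 is the only stereocentre set, and it is controlled by the carbinol configuration of (R)-linalool carried in the oxetane and inverted once, while C3 stays an epimer mixture that is erased later in the peroxycarbenium ion. The step needs regioselectivity for C6 over C8 and stereospecificity over ionisation to a free tertiary cation: the C5–C4–C3 tether makes C6 the only oxetane carbon within reach of a six-membered transition state (attack at C8 would need an eight-membered one), and the tethered nucleophile, the low temperature and the non-ionising solvent should keep the displacement concerted. The oxetane oxygen is released as the C8 hydroxyl, the handle for the side chain.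

Step 7
Reactants: 12 (6S)-6-(2-hydroxyethyl)-3-methoxy-6-methyl-1,2-dioxane
Product: 13 (6S)-6-[2-(tert-butyldiphenylsilyloxy)ethyl]-3-methoxy-6-methyl-1,2-dioxane (C3 epimers)
Conditions: t-BuPh2SiCl, imidazole, CH2Cl2, 0 °C → rt
Reagents that add atoms: tert-butyl(chloro)diphenylsilane, CC(C)(C)[Si](Cl)(c1ccccc1)c1ccccc1
Why: Standard silylation of the primary alcohol; the bulky silyl ether should survive the silyl triflate of step 10 and keeps the C8 oxygen from trapping the C3 cation.

Step 8
Reactants: 14 (S)-but-3-yn-2-ol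
Product: 15 (2S,3E)-4-[dimethyl(phenyl)silyl]but-3-en-2-ol
Conditions: PhMe2SiH (1.05 equiv), Pt2[(CH2=CHSiMe2)2O]3 (0.1 mol %, zerovalent platinum), P(t-Bu)3 (0.2 mol %), THF, 0 °C → rt
Reagents that add atoms: dimethylphenylsilane, C[SiH](C)c1ccccc1
Why: Platinum-catalysed syn hydrosilylation of the terminal alkyne places silicon on the terminal carbon and gives the (E)-vinylsilane, the bulky phosphine favouring the linear isomer, while the carbinol centre is untouched.

Step 9
Reactants: 15 (2S,3E)-4-[dimethyl(phenyl)silyl]but-3-en-2-ol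
Product: 17 methyl (3S,4E)-3-[dimethyl(phenyl)silyl]hex-4-enoate, via ketene acetal 16 (not isolated)
Conditions: MeC(OMe)3 (5 equiv), EtCO2H (0.1 equiv), toluene, reflux, MeOH distilled off
Reagents that add atoms: trimethyl orthoacetate, CC(OC)(OC)OC
Why: Johnson orthoester Claisen rearrangement through a chair transition state with the C-methyl group equatorial transfers the carbinol configuration suprafacially to the silicon-bearing carbon (S to S) and forms the (E)-alkene.

Step 10
Reactants: 13 (6S)-6-[2-(tert-butyldiphenylsilyloxy)ethyl]-3-methoxy-6-methyl-1,2-dioxane; 17 methyl (3S,4E)-3-[dimethyl(phenyl)silyl]hex-4-enoate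
Product: 19 methyl (3E,5S)-5-[(3S,6S)-6-[2-(tert-butyldiphenylsilyloxy)ethyl]-6-methyl-1,2-dioxan-3-yl]hex-3-enoate, via peroxycarbenium triflate 18 (not isolated)
Conditions: 17 (1.5 equiv), Me3SiOTf (1.1 equiv), CH2Cl2, −78 → −50 °C; aq. NaHCO3
Reagents that add atoms: none
Why: Hosomi–Sakurai-type substitution of the cyclic peroxyacetal through its peroxycarbenium ion, a known reaction of 3-alkoxy-1,2-dioxanes with allylsilanes, is run here with a chiral (E)-crotylsilane: attack anti to silicon (anti-SE2') fixes C2, and the antiperiplanar open transition state that places ring C4 next to the crotyl hydrogen gives the C2–C3 syn adduct and hence C3 as S, so that the reagent and not the distant C6 centre chooses the face of the cation.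

Step 11
Reactants: 19 methyl (3E,5S)-5-[(3S,6S)-6-[2-(tert-butyldiphenylsilyloxy)ethyl]-6-methyl-1,2-dioxan-3-yl]hex-3-enoate
Product: 22 (2R)-2-[(3S,6S)-6-[2-(tert-butyldiphenylsilyloxy)ethyl]-6-methyl-1,2-dioxan-3-yl]propanoic acid, via ozonide 20 (not isolated), via aldehyde 21 (not isolated)
Conditions: O3, CH2Cl2, −78 °C; PPh3 (1.05 equiv), −78 °C → rt; then NaClO2, NaH2PO4, 2-methyl-2-butene, t-BuOH/H2O, 0 °C → rt
Reagents that add atoms: ozone, [O-][O+]=O; sodium chlorite, [Na+].[O-]Cl=O
Why: Ozonolysis of the only alkene and Pinnick oxidation of the crude α-branched aldehyde under buffered conditions should give the acid without epimerising C2, dialkyl peroxides being inert to ozone, to PPh3 at low temperature and to chlorite.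

Step 12
Reactants: 22 (2R)-2-[(3S,6S)-6-[2-(tert-butyldiphenylsilyloxy)ethyl]-6-methyl-1,2-dioxan-3-yl]propanoic acid
Product: 23 methyl (2R)-2-[(3S,6S)-6-[2-(tert-butyldiphenylsilyloxy)ethyl]-6-methyl-1,2-dioxan-3-yl]propanoate
Conditions: Me3SiCHN2, toluene/MeOH (4:1), 0 °C
Reagents that add atoms: trimethylsilyldiazomethane, C[Si](C)(C)C=[N+]=[N-]
Why: Esterification with trimethylsilyldiazomethane is neutral and so avoids base at the β-peroxy ester, which could eliminate the peroxide from C3.

Step 13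
Reactants: 23 methyl (2R)-2-[(3S,6S)-6-[2-(tert-butyldiphenylsilyloxy)ethyl]-6-methyl-1,2-dioxan-3-yl]propanoate
Product: 24 methyl (2R)-2-[(3S,6S)-6-(2-hydroxyethyl)-6-methyl-1,2-dioxan-3-yl]propanoate
Conditions: HF·pyridine, pyridine, THF, 0 °C → rt
Reagents that add atoms: none
Why: Fluoride cleavage of the silyl ether under buffered acidic conditions frees the C8 hydroxyl without the base that could trigger Kornblum–DeLaMare fragmentation or β-elimination at the dioxane.

Step 14
Reactants: 24 methyl (2R)-2-[(3S,6S)-6-(2-hydroxyethyl)-6-methyl-1,2-dioxan-3-yl]propanoate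
Product: 25 methyl (2R)-2-[(3S,6S)-6-methyl-6-(2-oxoethyl)-1,2-dioxan-3-yl]propanoate
Conditions: Dess–Martin periodinane, NaHCO3, CH2Cl2, 0 °C → rt; used at once
Reagents that add atoms: none
Why: Dess–Martin oxidation under bicarbonate buffer stops at the aldehyde and leaves the O–O bond, the ester and C2 untouched.

Step 15
Reactants: 4 (2R)-2-methyl-2-(4-methylpent-3-en-1-yl)oxetane
Product: 26 (3S)-3-hydroperoxy-3,7-dimethyloct-6-en-1-ol
Conditions: anhydrous H2O2 in Et2O (10 equiv), Me3SiOTf (0.1 equiv), Et2O, −78 → 0 °C; aq. NaHCO3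
Reagents that add atoms: hydrogen peroxide, OO
Why: Lewis acid-activated opening of a 2,2-disubstituted oxetane by hydrogen peroxide is a known SN2-like substitution at the tertiary carbon with inversion, so the linalool configuration sets C14 in the sense of the target, and the primary C12 hydroxyl is released as the handle.

Step 16
Reactants: 26 (3S)-3-hydroperoxy-3,7-dimethyloct-6-en-1-ol
Product: 27 (3S)-3-hydroperoxy-3,7-dimethyloct-6-en-1-yl acetate
Conditions: Novozym 435 (immobilised Candida antarctica lipase B), isopropenyl acetate, t-BuOMe, rt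
Reagents that add atoms: isopropenyl acetate, CC(=C)OC(C)=O
Why: Lipase-catalysed transesterification acylates the unhindered primary alcohol, whereas the tertiary hydroperoxide is too hindered to be accepted by the enzyme, which differentiates the two OH groups.

Step 17
Reactants: 27 (3S)-3-hydroperoxy-3,7-dimethyloct-6-en-1-yl acetate
Product: 28 (3S)-3-[(2-methoxypropan-2-yl)peroxy]-3,7-dimethyloct-6-en-1-yl acetate
Conditions: 2-methoxypropene (3 equiv), PPTS (0.05 equiv), CH2Cl2, 0 °C
Reagents that add atoms: 2-methoxypropene, COC(C)=C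
Why: Acid-catalysed addition of the hydroperoxide to 2-methoxypropene gives the peroxyketal, the usual base- and ylide-stable protection of a hydroperoxide, and with the C12 oxygen acetylated no cyclic trioxepane can form.

Step 18
Reactants: 28 (3S)-3-[(2-methoxypropan-2-yl)peroxy]-3,7-dimethyloct-6-en-1-yl acetate
Product: 29 (3S)-3-[(2-methoxypropan-2-yl)peroxy]-3,7-dimethyloct-6-en-1-ol
Conditions: K2CO3 (0.2 equiv), MeOH, 0 °C → rt
Reagents that add atoms: none
Why: Carbonate-catalysed methanolysis (transesterification) removes the acetate, and a di-tertiary peroxyketal without α-hydrogen is inert to base.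

Step 19
Reactants: 29 (3S)-3-[(2-methoxypropan-2-yl)peroxy]-3,7-dimethyloct-6-en-1-ol
Product: 30 (3S)-3-[(2-methoxypropan-2-yl)peroxy]-3,7-dimethyloct-6-enal
Conditions: Dess–Martin periodinane, NaHCO3, CH2Cl2, 0 °C; used at once
Reagents that add atoms: none
Why: Buffered Dess–Martin oxidation gives the β-peroxy aldehyde without acid that would cleave the peroxyketal, and the aldehyde is used at once to avoid β-elimination.

Step 20
Reactants: 31 (S)-3-bromo-2-methylpropan-1-ol
Product: 32 (S)-(3-bromo-2-methylpropoxy)(tert-butyl)dimethylsilane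
Conditions: t-BuMe2SiCl, imidazole, CH2Cl2, 0 °C → rt
Reagents that add atoms: tert-butyl(chloro)dimethylsilane, CC(C)(C)[Si](C)(C)Cl
Why: Routine silylation of the primary alcohol, in which the stereocentre is not involved.

Step 21
Reactants: 32 (S)-(3-bromo-2-methylpropoxy)(tert-butyl)dimethylsilane
Product: 33 [(2S)-3-(tert-butyldimethylsilyloxy)-2-methylpropyl]triphenylphosphonium iodide
Conditions: PPh3 (1.5 equiv), NaI (1.2 equiv), i-Pr2NEt (0.1 equiv), MeCN, reflux
Reagents that add atoms: triphenylphosphine, c1ccc(cc1)P(c1ccccc1)c1ccccc1; sodium iodide, [Na+].[I-]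
Why: SN2 quaternisation of PPh3, speeded by in situ bromide–iodide exchange (Finkelstein) at the β-branched carbon, does not touch the stereocentre.

Step 22
Reactants: 30 (3S)-3-[(2-methoxypropan-2-yl)peroxy]-3,7-dimethyloct-6-enal; 33 [(2S)-3-(tert-butyldimethylsilyloxy)-2-methylpropyl]triphenylphosphonium iodide
Product: 35 tert-butyl{[(2R,3Z,6S)-6-[(2-methoxypropan-2-yl)peroxy]-2,6,10-trimethylundeca-3,9-dien-1-yl]oxy}dimethylsilane, via ylide 34 (not isolated)
Conditions: 33 (1.3 equiv), NaN(SiMe3)2 (1.25 equiv), THF, 0 °C; then 30, −78 °C → rt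
Reagents that add atoms: none
Why: Wittig olefination with a non-stabilised ylide forms C11=C12 (mainly Z, geometry unimportant) at low temperature, where addition to the aldehyde outruns enolisation and loss of the β-peroxy group, peroxyketals being known to tolerate phosphorus ylides.

Step 23
Reactants: 35 tert-butyl{[(2R,3Z,6S)-6-[(2-methoxypropan-2-yl)peroxy]-2,6,10-trimethylundeca-3,9-dien-1-yl]oxy}dimethylsilane
Product: 36 (2R,3Z,6S)-6-[(2-methoxypropan-2-yl)peroxy]-2,6,10-trimethylundeca-3,9-dien-1-ol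
Conditions: Bu4NF, THF, 0 °C → rt
Reagents that add atoms: none
Why: Fluoride desilylation frees the C9 hydroxyl, and the peroxyketal is stable to fluoride and base.

Step 24
Reactants: 36 (2R,3Z,6S)-6-[(2-methoxypropan-2-yl)peroxy]-2,6,10-trimethylundeca-3,9-dien-1-ol
Product: 37 (2R,3Z,6S)-6-[(2-methoxypropan-2-yl)peroxy]-2,6,10-trimethylundeca-3,9-dien-1-yl iodide
Conditions: PPh3, I2, imidazole (premixed), CH2Cl2, 0 °C
Reagents that add atoms: iodine, II
Why: Iodination of the primary alcohol through its alkoxyphosphonium ion (Appel-type, Garegg–Samuelsson conditions) with the premixed reagent keeps free PPh3 away from the hindered O–O bond and does not touch C10.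

Step 25
Reactants: 37 (2R,3Z,6S)-6-[(2-methoxypropan-2-yl)peroxy]-2,6,10-trimethylundeca-3,9-dien-1-yl iodide
Product: 38 [(2R,3Z,6S)-6-[(2-methoxypropan-2-yl)peroxy]-2,6,10-trimethylundeca-3,9-dien-1-yl]triphenylphosphonium iodide
Conditions: PPh3 (3 equiv), i-Pr2NEt (0.2 equiv), MeCN, 55 °C, dark
Reagents that add atoms: triphenylphosphine, c1ccc(cc1)P(c1ccccc1)c1ccccc1
Why: SN2 quaternisation of PPh3 by the primary iodide at moderate temperature, where the di-tertiary peroxyketal, shielded on both oxygens, should resist deoxygenation by the phosphine.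

Step 26
Reactants: 25 methyl (2R)-2-[(3S,6S)-6-methyl-6-(2-oxoethyl)-1,2-dioxan-3-yl]propanoate; 38 [(2R,3Z,6S)-6-[(2-methoxypropan-2-yl)peroxy]-2,6,10-trimethylundeca-3,9-dien-1-yl]triphenylphosphonium iodide
Product: 40 methyl (2R)-2-[(3S,6S)-6-[(2Z,4S,5Z,8S)-8-[(2-methoxypropan-2-yl)peroxy]-4,8,12-trimethyltrideca-2,5,11-trien-1-yl]-6-methyl-1,2-dioxan-3-yl]propanoate, via ylide 39 (not isolated)
Conditions: 38 (1.2 equiv), NaN(SiMe3)2 (1.15 equiv), THF, −78 → −20 °C; then 25, −78 → 0 °C
Reagents that add atoms: none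
Why: Wittig olefination joins C8 to C9, the ylide adding to the aldehyde at −78 °C faster than it can deprotonate C7 or C2, and the geometry of the new alkene does not matter.

Step 27
Reactants: 40 methyl (2R)-2-[(3S,6S)-6-[(2Z,4S,5Z,8S)-8-[(2-methoxypropan-2-yl)peroxy]-4,8,12-trimethyltrideca-2,5,11-trien-1-yl]-6-methyl-1,2-dioxan-3-yl]propanoate
Product: 41 methyl (2R)-2-[(3S,6R)-6-[(4S,8R)-8-[(2-methoxypropan-2-yl)peroxy]-4,8,12-trimethyltridec-11-en-1-yl]-6-methyl-1,2-dioxan-3-yl]propanoate
Conditions: KO2CN=NCO2K (excess, in portions), AcOH, CH2Cl2, 0 °C → rt; stopped when both disubstituted alkenes are consumed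
Reagents that add atoms: none
Why: Diimide transfers H2 in a concerted syn fashion to the two cis-disubstituted alkenes much faster than to the trisubstituted C17=C18 alkene and does not cleave O–O bonds, and any peroxyketal lost to acetic acid is of no concern since step 28 removes it.

Step 28
Reactants: 41 methyl (2R)-2-[(3S,6R)-6-[(4S,8R)-8-[(2-methoxypropan-2-yl)peroxy]-4,8,12-trimethyltridec-11-en-1-yl]-6-methyl-1,2-dioxan-3-yl]propanoate
Product: 42 methyl (2R)-2-[(3S,6R)-6-[(4R,8R)-8-hydroperoxy-4,8,12-trimethyltridec-11-en-1-yl]-6-methyl-1,2-dioxan-3-yl]propanoate (CNP0381652.2)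
Conditions: AcOH/THF/H2O (4:2:1), rt
Reagents that add atoms: none
Why: Mild aqueous acid hydrolyses the acetone-derived peroxyketal to the free C14 hydroperoxide and leaves the dioxane, the ester and the alkene intact.

**Compound list**
1 | (R)-(−)-linalool, (3R)-3,7-dimethylocta-1,6-dien-3-ol | C=C[C@](C)(O)CCC=C(C)C | starting material
2 | (3R)-3,7-dimethyloct-6-ene-1,3-diol | OCC[C@](C)(O)CCC=C(C)C | intermediate
3 | (3R)-3-hydroxy-3,7-dimethyloct-6-en-1-yl 4-methylbenzenesulfonate | Cc1ccc(cc1)S(=O)(=O)OCC[C@](C)(O)CCC=C(C)C | intermediate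
4 | (2R)-2-methyl-2-(4-methylpent-3-en-1-yl)oxetane | C1C[C@@](C)(CCC=C(C)C)O1 | intermediate
5 | 3,3-dimethyl-5-{2-[(2R)-2-methyloxetan-2-yl]ethyl}-1,2,4-trioxolane (ozonide, C5 epimers) | C1C[C@@](C)(CCC2OOC(C)(C)O2)O1 | intermediate
6 | 3-[(2R)-2-methyloxetan-2-yl]propanal | C1C[C@@](C)(CCC=O)O1 | intermediate
7 | (methoxymethyl)triphenylphosphonium chloride | [Cl-].COC[P+](c1ccccc1)(c1ccccc1)c1ccccc1 | starting material
8 | (methoxymethylene)triphenylphosphorane | COC=P(c1ccccc1)(c1ccccc1)c1ccccc1 | intermediate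
9 | (2R)-2-(4-methoxybut-3-en-1-yl)-2-methyloxetane (E/Z mixture) | C1C[C@@](C)(CCC=COC)O1 | intermediate
10 | 3-[(2R)-2-methyloxetan-2-yl]propanal O-oxide (carbonyl oxide) | C1C[C@@](C)(CCC=[O+][O-])O1 | intermediate
11 | 1-methoxy-3-[(2R)-2-methyloxetan-2-yl]propyl hydroperoxide (both C3 epimers) | C1C[C@@](C)(CCC(OC)OO)O1 | intermediate
12 | (6S)-6-(2-hydroxyethyl)-3-methoxy-6-methyl-1,2-dioxane (C3 epimers) | COC1CC[C@@](C)(CCO)OO1 | intermediate
13 | (6S)-6-[2-(tert-butyldiphenylsilyloxy)ethyl]-3-methoxy-6-methyl-1,2-dioxane (C3 epimers) | COC1CC[C@@](C)(CCO[Si](c2ccccc2)(c2ccccc2)C(C)(C)C)OO1 | intermediate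
14 | (S)-but-3-yn-2-ol | C[C@H](O)C#C | starting material
15 | (2S,3E)-4-[dimethyl(phenyl)silyl]but-3-en-2-ol | C[C@H](O)/C=C/[Si](C)(C)c1ccccc1 | intermediate
16 | {(1E,3S)-3-[(1-methoxyethenyl)oxy]but-1-en-1-yl}dimethyl(phenyl)silane (ketene acetal) | C[C@H](OC(=C)OC)/C=C/[Si](C)(C)c1ccccc1 | intermediate
17 | methyl (3S,4E)-3-[dimethyl(phenyl)silyl]hex-4-enoate | COC(=O)C[C@@H](/C=C/C)[Si](C)(C)c1ccccc1 | intermediate
18 | (6S)-6-[2-(tert-butyldiphenylsilyloxy)ethyl]-6-methyl-1,2-dioxan-3-ylium triflate (peroxycarbenium ion, C3=O2+) | C1=[O+]O[C@](C)(CCO[Si](c2ccccc2)(c2ccccc2)C(C)(C)C)CC1.[O-]S(=O)(=O)C(F)(F)F | intermediate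
19 | methyl (3E,5S)-5-[(3S,6S)-6-[2-(tert-butyldiphenylsilyloxy)ethyl]-6-methyl-1,2-dioxan-3-yl]hex-3-enoate | COC(=O)C/C=C/[C@H](C)[C@@H]1CC[C@@](C)(CCO[Si](c2ccccc2)(c2ccccc2)C(C)(C)C)OO1 | intermediate
20 | ozonide of 19 (3,5-disubstituted 1,2,4-trioxolane, epimers at the trioxolane carbons) | COC(=O)CC1OOC(O1)[C@H](C)[C@@H]2CC[C@@](C)(CCO[Si](c3ccccc3)(c3ccccc3)C(C)(C)C)OO2 | intermediate
21 | (2R)-2-[(3S,6S)-6-[2-(tert-butyldiphenylsilyloxy)ethyl]-6-methyl-1,2-dioxan-3-yl]propanal | O=C[C@H](C)[C@@H]1CC[C@@](C)(CCO[Si](c2ccccc2)(c2ccccc2)C(C)(C)C)OO1 | intermediate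
22 | (2R)-2-[(3S,6S)-6-[2-(tert-butyldiphenylsilyloxy)ethyl]-6-methyl-1,2-dioxan-3-yl]propanoic acid | OC(=O)[C@H](C)[C@@H]1CC[C@@](C)(CCO[Si](c2ccccc2)(c2ccccc2)C(C)(C)C)OO1 | intermediate
23 | methyl (2R)-2-[(3S,6S)-6-[2-(tert-butyldiphenylsilyloxy)ethyl]-6-methyl-1,2-dioxan-3-yl]propanoate | COC(=O)[C@H](C)[C@@H]1CC[C@@](C)(CCO[Si](c2ccccc2)(c2ccccc2)C(C)(C)C)OO1 | intermediate
24 | methyl (2R)-2-[(3S,6S)-6-(2-hydroxyethyl)-6-methyl-1,2-dioxan-3-yl]propanoate | COC(=O)[C@H](C)[C@@H]1CC[C@@](C)(CCO)OO1 | intermediate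
25 | methyl (2R)-2-[(3S,6S)-6-methyl-6-(2-oxoethyl)-1,2-dioxan-3-yl]propanoate | COC(=O)[C@H](C)[C@@H]1CC[C@@](C)(CC=O)OO1 | intermediate
26 | (3S)-3-hydroperoxy-3,7-dimethyloct-6-en-1-ol | OCC[C@](C)(CCC=C(C)C)OO | intermediate
27 | (3S)-3-hydroperoxy-3,7-dimethyloct-6-en-1-yl acetate | CC(=O)OCC[C@](C)(CCC=C(C)C)OO | intermediate
28 | (3S)-3-[(2-methoxypropan-2-yl)peroxy]-3,7-dimethyloct-6-en-1-yl acetate | CC(=O)OCC[C@](C)(CCC=C(C)C)OOC(C)(C)OC | intermediate
29 | (3S)-3-[(2-methoxypropan-2-yl)peroxy]-3,7-dimethyloct-6-en-1-ol | OCC[C@](C)(CCC=C(C)C)OOC(C)(C)OC | intermediate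
30 | (3S)-3-[(2-methoxypropan-2-yl)peroxy]-3,7-dimethyloct-6-enal | O=CC[C@](C)(CCC=C(C)C)OOC(C)(C)OC | intermediate
31 | (S)-3-bromo-2-methylpropan-1-ol | OC[C@H](C)CBr | starting material
32 | (S)-(3-bromo-2-methylpropoxy)(tert-butyl)dimethylsilane | CC(C)(C)[Si](C)(C)OC[C@H](C)CBr | intermediate
33 | [(2S)-3-(tert-butyldimethylsilyloxy)-2-methylpropyl]triphenylphosphonium iodide | [I-].CC(C)(C)[Si](C)(C)OC[C@H](C)C[P+](c1ccccc1)(c1ccccc1)c1ccccc1 | intermediate
34 | [(2S)-3-(tert-butyldimethylsilyloxy)-2-methylpropylidene]triphenylphosphorane | CC(C)(C)[Si](C)(C)OC[C@H](C)C=P(c1ccccc1)(c1ccccc1)c1ccccc1 | intermediate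
35 | tert-butyl{[(2R,3Z,6S)-6-[(2-methoxypropan-2-yl)peroxy]-2,6,10-trimethylundeca-3,9-dien-1-yl]oxy}dimethylsilane | CC(C)(C)[Si](C)(C)OC[C@H](C)/C=C\C[C@](C)(CCC=C(C)C)OOC(C)(C)OC | intermediate
36 | (2R,3Z,6S)-6-[(2-methoxypropan-2-yl)peroxy]-2,6,10-trimethylundeca-3,9-dien-1-ol | OC[C@H](C)/C=C\C[C@](C)(CCC=C(C)C)OOC(C)(C)OC | intermediate
37 | (2R,3Z,6S)-6-[(2-methoxypropan-2-yl)peroxy]-2,6,10-trimethylundeca-3,9-dien-1-yl iodide | IC[C@H](C)/C=C\C[C@](C)(CCC=C(C)C)OOC(C)(C)OC | intermediate
38 | [(2R,3Z,6S)-6-[(2-methoxypropan-2-yl)peroxy]-2,6,10-trimethylundeca-3,9-dien-1-yl]triphenylphosphonium iodide | [I-].c1ccccc1[P+](c1ccccc1)(c1ccccc1)C[C@H](C)/C=C\C[C@](C)(CCC=C(C)C)OOC(C)(C)OC | intermediate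
39 | [(2R,3Z,6S)-6-[(2-methoxypropan-2-yl)peroxy]-2,6,10-trimethylundeca-3,9-dien-1-ylidene]triphenylphosphorane | c1ccccc1P(c1ccccc1)(c1ccccc1)=C[C@H](C)/C=C\C[C@](C)(CCC=C(C)C)OOC(C)(C)OC | intermediate
40 | methyl (2R)-2-[(3S,6S)-6-[(2Z,4S,5Z,8S)-8-[(2-methoxypropan-2-yl)peroxy]-4,8,12-trimethyltrideca-2,5,11-trien-1-yl]-6-methyl-1,2-dioxan-3-yl]propanoate | COC(=O)[C@H](C)[C@@H]1CC[C@@](C)(C/C=C\[C@H](C)/C=C\C[C@](C)(CCC=C(C)C)OOC(C)(C)OC)OO1 | intermediate
41 | methyl (2R)-2-[(3S,6R)-6-[(4S,8R)-8-[(2-methoxypropan-2-yl)peroxy]-4,8,12-trimethyltridec-11-en-1-yl]-6-methyl-1,2-dioxan-3-yl]propanoate | COC(=O)[C@H](C)[C@@H]1CC[C@@](C)(CCC[C@H](C)CCC[C@](C)(CCC=C(C)C)OOC(C)(C)OC)OO1 | intermediate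
42 | methyl (2R)-2-[(3S,6R)-6-[(4R,8R)-8-hydroperoxy-4,8,12-trimethyltridec-11-en-1-yl]-6-methyl-1,2-dioxan-3-yl]propanoate, (2R,3S,6R,10R,14R) in chain numbering | COC(=O)[C@H](C)[C@@H]1CC[C@@](C)(CCC[C@H](C)CCC[C@](C)(CCC=C(C)C)OO)OO1 | target

**Step count and risks**

Total step count: 28. Longest linear sequence: 15 steps (1 to 42 through the dioxane core: steps 1–7, 10–14, 26–28).

Steps most likely to fail:

Step 10. The crotylsilane may add to the peroxycarbenium ion with poor facial selectivity, or through a synclinal transition state that gives the 2,3-anti isomer, and the Lewis acid may also induce heterolysis of the O–O bond. The fallback gives up reagent control and relies on separation. It sets out from 13. A Mukaiyama-type substitution of 13 with the silyl ketene acetal of S-ethyl propanethioate, 1-(ethylsulfanyl)-1-(trimethylsilyloxy)prop-1-ene, and Me3SiOTf or SnCl4 in CH2Cl2 at −78 °C, a known reaction of 3-alkoxy-1,2-dioxanes and dioxolanes, would give S-ethyl (2R)-2-[(3S,6S)-6-[2-(tert-butyldiphenylsilyloxy)ethyl]-6-methyl-1,2-dioxan-3-yl]propanethioate F1 beside its diastereomers. F1 is separated from them by chromatography. Methanolysis of the thioester group of F1 with AgO2CCF3 in MeOH then comes back to the route at 23.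

Step 6. The hydroperoxyacetal may ionise (loss of methanol or of hydrogen peroxide) faster than the oxetane is activated, the opening may drift towards a free tertiary cation with erosion of the C6 configuration, or the freed C8 hydroxyl may transacetalise at C3. The fallback forms the C6–O bond intermolecularly and closes the ring at C3 instead. It sets out from 26, which already carries the inverted peroxy centre. Ozonolysis of 26 in CH2Cl2/MeOH at −78 °C without reductant cleaves the trisubstituted alkene to (4S)-4-hydroperoxy-6-hydroxy-4-methylhexanal F2. F2 should close at once to the cyclic peroxyhemiacetal (6S)-6-(2-hydroxyethyl)-6-methyl-1,2-dioxan-3-ol F3. Treatment of F3 with MeOH and catalytic TsOH then gives 12, where the fallback rejoins the route.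

Step 25. During the slow quaternisation of the β-branched iodide the phosphine may deoxygenate the peroxyketal, or the peroxyketal may be lost thermally. The fallback avoids a phosphonium salt on the peroxide fragment and sets out from 36. Mitsunobu reaction of 36 with 1-phenyl-1H-tetrazole-5-thiol, PPh3 and diisopropyl azodicarboxylate in THF at 0 °C would give 5-{[(2R,3Z,6S)-6-[(2-methoxypropan-2-yl)peroxy]-2,6,10-trimethylundeca-3,9-dien-1-yl]sulfanyl}-1-phenyl-1H-tetrazole F4. Buffered oxidation of F4 with H2O2 and catalytic (NH4)6Mo7O24 gives 5-{[(2R,3Z,6S)-6-[(2-methoxypropan-2-yl)peroxy]-2,6,10-trimethylundeca-3,9-dien-1-yl]sulfonyl}-1-phenyl-1H-tetrazole F5. Julia–Kocienski olefination of F5 with 25, run with KN(SiMe3)2 in DME at −60 °C, gives the 8E isomer of 40, methyl (2R)-2-[(3S,6S)-6-[(2E,4S,5Z,8S)-8-[(2-methoxypropan-2-yl)peroxy]-4,8,12-trimethyltrideca-2,5,11-trien-1-yl]-6-methyl-1,2-dioxan-3-yl]propanoate F6. F6 is reduced with diimide under the conditions of step 27 and comes back to the route at 41.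

Further compounds
F1 | step 10 | S-ethyl (2R)-2-[(3S,6S)-6-[2-(tert-butyldiphenylsilyloxy)ethyl]-6-methyl-1,2-dioxan-3-yl]propanethioate | CCSC(=O)[C@H](C)[C@@H]1CC[C@@](C)(CCO[Si](c2ccccc2)(c2ccccc2)C(C)(C)C)OO1
F2 | step 6 | (4S)-4-hydroperoxy-6-hydroxy-4-methylhexanal | O=CCC[C@@](C)(CCO)OO
F3 | step 6 | (6S)-6-(2-hydroxyethyl)-6-methyl-1,2-dioxan-3-ol (C3 epimers) | OC1CC[C@@](C)(CCO)OO1
F4 | step 25 | 5-{[(2R,3Z,6S)-6-[(2-methoxypropan-2-yl)peroxy]-2,6,10-trimethylundeca-3,9-dien-1-yl]sulfanyl}-1-phenyl-1H-tetrazole | c1ccccc1-n1nnnc1SC[C@H](C)/C=C\C[C@](C)(CCC=C(C)C)OOC(C)(C)OC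
F5 | step 25 | 5-{[(2R,3Z,6S)-6-[(2-methoxypropan-2-yl)peroxy]-2,6,10-trimethylundeca-3,9-dien-1-yl]sulfonyl}-1-phenyl-1H-tetrazole | c1ccccc1-n1nnnc1S(=O)(=O)C[C@H](C)/C=C\C[C@](C)(CCC=C(C)C)OOC(C)(C)OC
F6 | step 25 | methyl (2R)-2-[(3S,6S)-6-[(2E,4S,5Z,8S)-8-[(2-methoxypropan-2-yl)peroxy]-4,8,12-trimethyltrideca-2,5,11-trien-1-yl]-6-methyl-1,2-dioxan-3-yl]propanoate | COC(=O)[C@H](C)[C@@H]1CC[C@@](C)(C/C=C/[C@H](C)/C=C\C[C@](C)(CCC=C(C)C)OOC(C)(C)OC)OO1
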